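4 questions stood, and I read them as asking how far each flask gets towards an even split of G and X.

| flask | G | J | Q | remark | time | volume of the second phase over the first |
|---|---|---|---|---|---|---|
| cedar | 0.66 M | 0.66 M | 9.2 mM | run made earlier |  |  |
| elm | 0.66 M | 0.66 M | 15 mM | run made earlier |  |  |
| maple | 1.3 M | 0.66 M | 6.6 mM | run made earlier |  |  |
| Wednesday's | 0.66 M | 0.660 M | 6.6 mM |  | 80 min | 0.25 |
| Sunday's | 0.66 M | 0.660 M | 6.6 mM |  | 200 min | 0.25 |

| run | time / min | X / % | G / % |
|---|---|---|---|
| cedar | 8.00 | 1.9 | 98.0 |
| cedar | 15.0 | 3.8 | 95.0 |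
| cedar | 25.0 | 6.1 | 93.8 |
| cedar | 50.0 | 10.0 | 91.5 |
| cedar | 90.0 | 16.7 | 82.2 |
| elm | 8.00 | 1.7 | 95.1 |
| elm | 15.0 | 3.0 | 95.2 |
| elm | 25.0 | 7.6 | 93.6 |
| elm | 50.0 | 12.4 | 85.8 |
| elm | 90.0 | 20.2 | 79.1 |
| maple | 8.00 | 2.1 | 99.8 |
| maple | 25.0 | 1.9 | 96.2 |
| maple | 40.0 | 4.0 | 96.7 |
| maple | 60.0 | 7.2 | 93.7 |
| maple | 90.0 | 8.4 | 91.8 |

(each reading ± 1 percentage point)

- which of these there is most of at the end, counted by the G in it, Wednesday's (G / X)
- which of these there is most of at the end, counted by the G in it, Sunday's (G / X)
- the largest of these amounts at the end, in percent of the G charged, Wednesday's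
- the largest of these amounts at the end, in percent of the G charged, Sunday's

- in the second phase: J, L; everything else is in the first
- charges count per volume of the first phase; a concentration in a rate is the amount of a species over the volume of its own phase; every rate counts per litre of the first phase
- what may be going on: Q + J <-> Z + L; G + Z -> X + Q; 2 Q <-> D
- the earlier runs hold the two phases in the same ratio of volumes as the flask asked about

X equals G once half of the charged G has reacted, so I took that symmetric point as my zero and reckoned the even-split time, the charged [G] over twice the pace at which X forms, with that pace held constant. Cedar made X at 1.22 mM min⁻¹ over its 90.0 min. Going from cedar's 9.2 mM of Q to elm's 15 mM raised X by a factor of 1.21, near the root of the Q ratio, 1.28, which pointed to catalyst stored as D, an off-cycle reservoir. I therefore scaled by the root, to 1.04 mM min⁻¹ at 6.6 mM. The even-split time came to 318 min, later than Sunday's 200 min, so I expected G to lead in both flasks, at 87.4 % on Wednesday's and 68.6 % on Sunday's.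

The forecast gave G at 87 % on Wednesday's and G at 74 % on Sunday's, slowing the pace through “J depletion plus L reversing the first step”.

Wednesday's flask gave G at 86.5 %. Sunday's flask gave G at 74.0 %.

    Q + J ⇌ Z + L (K = 0.670, k = 0.890 L mol⁻¹ min⁻¹)
    G + Z → X + Q (k = 1.60 L mol⁻¹ min⁻¹)
    2 Q ⇌ D, settled at all times (K = 5700 L mol⁻¹)

In Sunday's flask at 200 min, by the forward rate of Q + J -> Z + L alone, Q had a half-life of 0.40 min and J one of 4.8 h, far longer. So Q turned over within minutes while J fell over hours, and Sunday's, with X at 26.0 %, stood short of the even split, as its even-split time of 318 min said. The neighbour flask, Sunday's with 0.17 M of G, ended with X at 54.6 % against G at 45.4 %, a mean pace of 0.464 mM min⁻¹, slower than the 1.04 mM min⁻¹ I had reckoned for Sunday's, so at its own mean pace its even-split time is 183 min, earlier than its 200 min.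

(The readings were computed from invented constants.)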